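**Plan**

- The guiding feature is the butenolide ring (O1, C2, C3, C4, C5). C4 carries an aryl group and C5 carries H, an arylmethyl group and O1, which is what a 2,3-allenoic acid gives when it is arylated at its central carbon and lactonised at its terminus.
- Retrosynthesis removes the two phenolic silyl groups and the enol methyl group, then cuts O1–C5 and C4–aryl together (aryl iodide plus 2-methoxy-2,3-allenoic acid). The allene C2=C3 bond is cut next (phosphonoacetate plus a ketene from an arylpropanoic acid), and the arene–prenyl bond last.
- Forward, the chain is assembled by ortho-prenylation of methyl 3-(4-hydroxyphenyl)propanoate, silylation, hydrolysis and ketene olefination to the allenoate. The butenolide, the only ring made, closes in step 7 with the 4-aryl group attached; demethylation and desilylation finish the route.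
- The allene axis is secured as (P) by resolution of the acid as an amine salt and is transferred to C5 (R) in the ring closure; the target has no other stereocentre.
- Both phenols carry triisopropylsilyl groups (stable to hydroxide) and the enol oxygen carries methyl (removed by chelation-assisted BCl3, and its methyl ester hydrolyses under mild conditions).

Key step: step 7

Assumption: 1-phenylethylamine is used as the enantiomer, chosen by trial, whose salt with the (P)-acid is the less soluble one.

Abbreviations: prenyl = 3-methylbut-2-en-1-yl; lactone numbering O1, C2 (C=O), C3, C4, C5; (P) is the helical descriptor of the allene axis (equivalent to aS).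

**Route**

Step 1
Reactants: 1 methyl 3-(4-hydroxyphenyl)propanoate; 2 prenyl bromide
Product: 3 methyl 3-(4-hydroxy-3-prenylphenyl)propanoate
Conditions: NaH (1.05 equiv), toluene, 0 °C → rt; then 2 (1.0 equiv), rt
Reagents that add atoms: none
Why: Ortho-C-alkylation of a sodium phenoxide: in a non-coordinating solvent the tight ion pair should react at carbon next to oxygen (the para position is blocked), and the O-prenyl ether and diprenylated material should be separable by chromatography.

Step 2
Reactants: 3 methyl 3-(4-hydroxy-3-prenylphenyl)propanoate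
Product: 4 methyl 3-[3-prenyl-4-(triisopropylsilyloxy)phenyl]propanoate
Conditions: i-Pr3SiCl, imidazole, DMF, rt → 40 °C
Reagents that add atoms: triisopropylsilyl chloride, CC(C)[Si](Cl)(C(C)C)C(C)C
Why: Standard silylation of a phenol with a silyl chloride and imidazole, the bulky silyl ether being chosen because it must survive two hydroxide hydrolyses, zerovalent palladium with an amine at 70 °C and BCl3.

Step 3
Reactants: 4 methyl 3-[3-prenyl-4-(triisopropylsilyloxy)phenyl]propanoate
Product: 5 3-[3-prenyl-4-(triisopropylsilyloxy)phenyl]propanoic acid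
Conditions: LiOH·H2O, THF/MeOH/H2O, rt; then 0.5 M HCl to pH 3, 0 °C
Reagents that add atoms: lithium hydroxide, [Li+].[OH-]
Why: Saponification of an unhindered methyl ester, under which the hindered aryl silyl ether and the trisubstituted alkene should be inert.

Step 4
Reactants: 5 3-[3-prenyl-4-(triisopropylsilyloxy)phenyl]propanoic acid; 6 methyl 2-(dimethoxyphosphoryl)-2-methoxyacetate
Product: 9 methyl 2-methoxy-5-[3-prenyl-4-(triisopropylsilyloxy)phenyl]penta-2,3-dienoate (racemic), via acid chloride 7 (not isolated), via ketene 8 (not isolated)
Conditions: 1-chloro-N,N,2-trimethylprop-1-en-1-amine, CH2Cl2, 0 °C → rt; this solution and Et3N added to 6/NaH in THF, −78 °C → rt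
Reagents that add atoms: none
Why: Horner–Wadsworth–Emmons olefination of a ketene: the acid chloride is formed without HCl (which could add to the prenyl alkene), Et3N dehydrochlorinates it to the monosubstituted ketene, the phosphonate carbanion adds to the ketene carbonyl carbon and the resulting enolate oxygen expels dimethyl phosphate through a four-membered ring to give the allene (direct C-acylation of the carbanion followed by enolisation reaches the same enolate).

Step 5
Reactants: 9 methyl 2-methoxy-5-[3-prenyl-4-(triisopropylsilyloxy)phenyl]penta-2,3-dienoate (racemic)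
Product: 11 1-phenylethylammonium (P)-2-methoxy-5-[3-prenyl-4-(triisopropylsilyloxy)phenyl]penta-2,3-dienoate, via racemic acid 10 (not isolated)
Conditions: LiOH·H2O, THF/H2O, 0 °C; cold 0.5 M HCl to pH 3, t-BuOMe extraction; 1-phenylethylamine (1.0 equiv, enantiomer that gives 11 as the less soluble salt), t-BuOMe/heptane, fractional crystallisation to constant rotation
Reagents that add atoms: lithium hydroxide, [Li+].[OH-]; 1-phenylethylamine, CC(N)c1ccccc1
Why: Ester saponification followed by classical resolution through diastereomeric ammonium salts, an established way to enantioenriched 2,3-allenoic acids, which selects the (P) axis and at the same time keeps the acid-sensitive alkoxyallene acid in a stable salt form.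

Step 6
Reactants: 12 4-iodophenol
Product: 13 (4-iodophenoxy)triisopropylsilane
Conditions: i-Pr3SiCl, imidazole, DMF, rt
Reagents that add atoms: triisopropylsilyl chloride, CC(C)[Si](Cl)(C(C)C)C(C)C
Why: Standard phenol silylation with a silyl chloride and imidazole, giving the same protecting group on both phenols so that one fluoride step removes both at the end.

Step 7
Reactants: 11 1-phenylethylammonium (P)-2-methoxy-5-[3-prenyl-4-(triisopropylsilyloxy)phenyl]penta-2,3-dienoate; 13 (4-iodophenoxy)triisopropylsilane
Product: 14 (5R)-3-methoxy-5-{[3-prenyl-4-(triisopropylsilyloxy)phenyl]methyl}-4-[4-(triisopropylsilyloxy)phenyl]furan-2(5H)-one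
Conditions: Pd(PPh3)4 (5 mol %), 13 (1.2 equiv), degassed MeCN, 70 °C, no inorganic base
Reagents that add atoms: none
Why: Oxidative addition of 13 to zerovalent palladium gives an arylpalladium iodide (divalent palladium) that binds the distal double bond of the allene (allene C3=C4, the future lactone C4 and C5) on the face turned away from the carboxylate; the carboxylate oxygen adds to the terminus anti to the metal, and reductive elimination from the 4-palladated furanone forms the C4–aryl bond and returns zerovalent palladium. The closest known reaction is the palladium-catalysed coupling–cyclisation of amine salts of enantioenriched 2-alkyl- and 2-aryl-2,3-allenoic acids with aryl iodides to 4-aryl butenolides, applied here to a 2-methoxy member of the same substrate class. The butenolide, the only ring formed, closes by a 5-endo-trig oxypalladation that makes O1–C5. C5 is the only new stereocentre and is set by the allene axis: the carboxylate can reach the terminus only from its own side, so with H and the arylmethyl group fixed on that carbon the (P)-acid should give (5R). The step needs anti-oxypalladation to outrun carbopalladation to a π-allylpalladium species that could lose configuration by σ–π–σ isomerisation (the constitution would be the same either way); this should be favoured by the preformed soluble ammonium carboxylate, by the absence of silver salts and carbonate bases, and by the fully substituted C2=C3 bond, which steers the metal to the distal bond. The trisubstituted prenyl alkene and the aryl silyl ethers should not react under these conditions.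

Step 8
Reactants: 14 (5R)-3-methoxy-5-{[3-prenyl-4-(triisopropylsilyloxy)phenyl]methyl}-4-[4-(triisopropylsilyloxy)phenyl]furan-2(5H)-one
Product: 15 (5R)-3-hydroxy-5-{[3-prenyl-4-(triisopropylsilyloxy)phenyl]methyl}-4-[4-(triisopropylsilyloxy)phenyl]furan-2(5H)-one
Conditions: BCl3 (1 M in CH2Cl2, 3 equiv), CH2Cl2, −78 → −20 °C; pH 7 phosphate buffer
Reagents that add atoms: none
Why: Chelation-assisted Lewis-acid O-demethylation, in which BCl3 bridges the lactone carbonyl and the neighbouring methoxy oxygen and chloride removes the methyl group by SN2, should at low temperature leave the aryl silyl ethers, the prenyl alkene and C5 untouched.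

Step 9
Reactants: 15 (5R)-3-hydroxy-5-{[3-prenyl-4-(triisopropylsilyloxy)phenyl]methyl}-4-[4-(triisopropylsilyloxy)phenyl]furan-2(5H)-one
Product: 16 (5R)-3-hydroxy-4-(4-hydroxyphenyl)-5-[(4-hydroxy-3-prenylphenyl)methyl]furan-2(5H)-one
Conditions: n-Bu4NF, AcOH (1:1, 3 equiv), THF, 0 °C
Reagents that add atoms: none
Why: Fluoride-induced desilylation of aryl silyl ethers, buffered with AcOH so that the base-sensitive C5–H of the 4-aryl butenolide should not epimerise and the o-prenylphenol should not cyclise to a chroman.

**Compound list**

1 | methyl 3-(4-hydroxyphenyl)propanoate | COC(=O)CCc1ccc(O)cc1 | starting material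
2 | prenyl bromide (1-bromo-3-methylbut-2-ene) | CC(C)=CCBr | starting material
3 | methyl 3-(4-hydroxy-3-prenylphenyl)propanoate | COC(=O)CCc1ccc(O)c(CC=C(C)C)c1 | intermediate
4 | methyl 3-[3-prenyl-4-(triisopropylsilyloxy)phenyl]propanoate | COC(=O)CCc1ccc(O[Si](C(C)C)(C(C)C)C(C)C)c(CC=C(C)C)c1 | intermediate
5 | 3-[3-prenyl-4-(triisopropylsilyloxy)phenyl]propanoic acid | OC(=O)CCc1ccc(O[Si](C(C)C)(C(C)C)C(C)C)c(CC=C(C)C)c1 | intermediate
6 | methyl 2-(dimethoxyphosphoryl)-2-methoxyacetate | COC(C(=O)OC)P(=O)(OC)OC | starting material
7 | 3-[3-prenyl-4-(triisopropylsilyloxy)phenyl]propanoyl chloride | O=C(Cl)CCc1ccc(O[Si](C(C)C)(C(C)C)C(C)C)c(CC=C(C)C)c1 | intermediate (not isolated)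
8 | 3-[3-prenyl-4-(triisopropylsilyloxy)phenyl]prop-1-en-1-one (ketene) | O=C=CCc1ccc(O[Si](C(C)C)(C(C)C)C(C)C)c(CC=C(C)C)c1 | intermediate (not isolated)
9 | methyl 2-methoxy-5-[3-prenyl-4-(triisopropylsilyloxy)phenyl]penta-2,3-dienoate, racemic | COC(=O)C(OC)=C=CCc1ccc(O[Si](C(C)C)(C(C)C)C(C)C)c(CC=C(C)C)c1 | intermediate
10 | 2-methoxy-5-[3-prenyl-4-(triisopropylsilyloxy)phenyl]penta-2,3-dienoic acid, racemic | OC(=O)C(OC)=C=CCc1ccc(O[Si](C(C)C)(C(C)C)C(C)C)c(CC=C(C)C)c1 | intermediate (not isolated)
11 | 1-phenylethylammonium (P)-2-methoxy-5-[3-prenyl-4-(triisopropylsilyloxy)phenyl]penta-2,3-dienoate (1:1 salt; the amine, a single enantiomer, is drawn without its configuration throughout) | [O-]C(=O)C(OC)=[C@]=C([H])Cc1ccc(O[Si](C(C)C)(C(C)C)C(C)C)c(CC=C(C)C)c1.CC([NH3+])c1ccccc1 | intermediate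
12 | 4-iodophenol | Oc1ccc(I)cc1 | starting material
13 | (4-iodophenoxy)triisopropylsilane | Ic1ccc(O[Si](C(C)C)(C(C)C)C(C)C)cc1 | intermediate
14 | (5R)-3-methoxy-5-{[3-prenyl-4-(triisopropylsilyloxy)phenyl]methyl}-4-[4-(triisopropylsilyloxy)phenyl]furan-2(5H)-one | CC(C)=CCc1cc(C[C@H]2OC(=O)C(OC)=C2c2ccc(O[Si](C(C)C)(C(C)C)C(C)C)cc2)ccc1O[Si](C(C)C)(C(C)C)C(C)C | intermediate
15 | (5R)-3-hydroxy-5-{[3-prenyl-4-(triisopropylsilyloxy)phenyl]methyl}-4-[4-(triisopropylsilyloxy)phenyl]furan-2(5H)-one | CC(C)=CCc1cc(C[C@H]2OC(=O)C(O)=C2c2ccc(O[Si](C(C)C)(C(C)C)C(C)C)cc2)ccc1O[Si](C(C)C)(C(C)C)C(C)C | intermediate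
16 | (5R)-3-hydroxy-4-(4-hydroxyphenyl)-5-[(4-hydroxy-3-prenylphenyl)methyl]furan-2(5H)-one | CC(C)=CCc1cc(C[C@H]2OC(=O)C(O)=C2c2ccc(O)cc2)ccc1O | target

Total step count: 9. Longest linear sequence: 8 steps (steps 1, 2, 3, 4, 5, 7, 8, 9); step 6 is a one-step side branch.

**Steps most likely to fail**

Step 5. The diastereomeric salts may fail to crystallise or may differ too little in solubility, so that no enrichment results; the allenoate may also isomerise under hydroxide. The fallback sets out from racemic ester 9 and separates the enantiomers physically: preparative chromatography on a cellulose tris(3,5-dimethylphenylcarbamate) stationary phase should give methyl (P)-2-methoxy-5-[3-prenyl-4-(triisopropylsilyloxy)phenyl]penta-2,3-dienoate F1. Cold LiOH hydrolysis and careful acidification then give (P)-2-methoxy-5-[3-prenyl-4-(triisopropylsilyloxy)phenyl]penta-2,3-dienoic acid F2 in solution, and one equivalent of 1-phenylethylamine converts it into salt 11, where the route is rejoined without any crystallisation-based enrichment.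

Step 4. The monosubstituted ketene may dimerise, the C-acylated phosphonate may stall before phosphate elimination, or the amine may isomerise the allenoate to the conjugated dienoate. The fallback sets out from acid 5 (converted into chloride 7 as in step 4) and builds the allene by elimination instead of olefination. Crossed Claisen acylation of the lithium enolate of methyl methoxyacetate (LiN(i-Pr)2, two equivalents, THF, −78 °C) with 7 should give methyl 2-methoxy-3-oxo-5-[3-prenyl-4-(triisopropylsilyloxy)phenyl]pentanoate F3. O-Triflation of its enolate (LiN(SiMe3)2, Tf2O, THF, −78 °C) gives methyl 2-methoxy-5-[3-prenyl-4-(triisopropylsilyloxy)phenyl]-3-(trifluoromethylsulfonyloxy)pent-2-enoate F4, and a second equivalent of LiN(SiMe3)2 removes a C4 proton with loss of triflate, a known route from 2-substituted β-keto esters to allenoates, returning to the route at 9.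

Step 7. Part of the material may pass through carbopalladation and a configurationally labile π-allylpalladium species, eroding the enantiomeric purity, and oxidative addition of the electron-rich iodide may be slow. The fallback sets out from salt 11 and separates ring closure from arylation. Iodolactonisation (I2, MeCN, 0 °C) adds iodine and the carboxylate anti across the distal double bond, with the oxygen again delivered from its own side, and should give (5R)-4-iodo-3-methoxy-5-{[3-prenyl-4-(triisopropylsilyloxy)phenyl]methyl}furan-2(5H)-one F5. Iodide 13 is converted (n-BuLi, B(O-i-Pr)3, THF, −78 °C; aqueous NH4Cl) into [4-(triisopropylsilyloxy)phenyl]boronic acid F6, and Suzuki–Miyaura coupling of F5 with F6 (Pd(OAc)2, SPhos, K3PO4, toluene/H2O, 40 °C) should give 14, where the route is rejoined.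

**Further compounds**

F1 | step 5 | methyl (P)-2-methoxy-5-[3-prenyl-4-(triisopropylsilyloxy)phenyl]penta-2,3-dienoate | COC(=O)C(OC)=[C@]=C([H])Cc1ccc(O[Si](C(C)C)(C(C)C)C(C)C)c(CC=C(C)C)c1
F2 | step 5 | (P)-2-methoxy-5-[3-prenyl-4-(triisopropylsilyloxy)phenyl]penta-2,3-dienoic acid | OC(=O)C(OC)=[C@]=C([H])Cc1ccc(O[Si](C(C)C)(C(C)C)C(C)C)c(CC=C(C)C)c1
F3 | step 4 | methyl 2-methoxy-3-oxo-5-[3-prenyl-4-(triisopropylsilyloxy)phenyl]pentanoate (racemic) | COC(=O)C(OC)C(=O)CCc1ccc(O[Si](C(C)C)(C(C)C)C(C)C)c(CC=C(C)C)c1
F4 | step 4 | methyl 2-methoxy-5-[3-prenyl-4-(triisopropylsilyloxy)phenyl]-3-(trifluoromethylsulfonyloxy)pent-2-enoate | COC(=O)C(OC)=C(OS(=O)(=O)C(F)(F)F)CCc1ccc(O[Si](C(C)C)(C(C)C)C(C)C)c(CC=C(C)C)c1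
F5 | step 7 | (5R)-4-iodo-3-methoxy-5-{[3-prenyl-4-(triisopropylsilyloxy)phenyl]methyl}furan-2(5H)-one | CC(C)=CCc1cc(C[C@H]2OC(=O)C(OC)=C2I)ccc1O[Si](C(C)C)(C(C)C)C(C)C
F6 | step 7 | [4-(triisopropylsilyloxy)phenyl]boronic acid | OB(O)c1ccc(O[Si](C(C)C)(C(C)C)C(C)C)cc1
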